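**Retrosynthetic overview**
1. Target 25 is (13E)-6β-hydroxy-3α,19-bis(3-methylbutanoyloxy)labda-8,13-dien-15-oic acid. Late stage: the 3α and 6β carbinols come from 3,6-dione 22 by equatorial hydride delivery, the esters by acylation, and C12–C16 by acetoacetate-dianion alkylation of the C-11 bromide 14 followed by enol phosphate/cuprate methylation.
2. Key disconnection: ring B (C5–C6–C7–C8–C9–C10) is opened across C7–C8 and C9–C10. This gives the ring-A 2-ethoxy diene 9 (C7=C6(OEt)–C5=C10, with C5=C10 inside ring A) and methyl but-2-ynoate 10 (C17–C8≡C9–C11), joined by an intermolecular Diels–Alder reaction.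
3. Enabling feature: in ring B the tetrasubstituted C8=C9 bond is homoallylic to the C-6 oxygen (C6–C7–C8=C9, with O-6 "para" to C-9, which carries C-11), and quaternary C-10 sits next to C-5. This is the pattern a 2-oxy-diene/alkynoate [4+2] produces. C-6 arrives as a masked ketone that later fixes C-5 (equilibration) and C-6 (hydride from the α face).
4. Ring order: ring A first, from 2-methylcyclohexane-1,3-dione (hydroxymethylation, then a CBS desymmetrisation that sets C-4; the 3β-silyloxy group steers the cycloaddition and is later inverted by oxidation/reduction). Ring B is closed last, in the key step.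

Key step: step 8

Assumption: bicyclic compounds are named with labdane numbering in the normal 10β-CH3 series (C-17 on C-8, C-18 = 4α-CH3, C-19 = 4β-CH2O, C-20 on C-10), and reagents sold as solutions (LDA, KHMDS, DIBAL-H, TBAF, L-Selectride, catecholborane) are used as purchased.

Step 1
Reactants: 1 2-methylcyclohexane-1,3-dione
Product: 2 2-(hydroxymethyl)-2-methylcyclohexane-1,3-dione
Conditions: 37% aq. CH2O, NaHCO3 (cat.), THF–H2O, rt
Reagents that add atoms: formaldehyde C=O
Why: Aldol-type hydroxymethylation of the acidic 2-alkyl-1,3-dione at C-2 puts the future C-19 on the future C-4 without creating a stereocentre, and the weak base should avoid retro-Claisen ring opening.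

Step 2
Reactants: 2 2-(hydroxymethyl)-2-methylcyclohexane-1,3-dione
Product: 3 2-[(tert-butyldimethylsilyloxy)methyl]-2-methylcyclohexane-1,3-dione
Conditions: TBSOTf, 2,6-lutidine, CH2Cl2, −78 °C
Reagents that add atoms: tert-butyldimethylsilyl trifluoromethanesulfonate CC(C)(C)[Si](C)(C)OS(=O)(=O)C(F)(F)F
Why: Silylation of the primary alcohol under non-nucleophilic conditions blocks retro-aldol loss of formaldehyde and makes the CH2O arm clearly larger than the methyl group for step 3.

Step 3
Reactants: 3 2-[(tert-butyldimethylsilyloxy)methyl]-2-methylcyclohexane-1,3-dione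
Product: 4 (2S,3S)-2-[(tert-butyldimethylsilyloxy)methyl]-3-hydroxy-2-methylcyclohexan-1-one
Conditions: (R)-Me-CBS (20 mol%), catecholborane (1.1 equiv), PhMe, −78 → −40 °C; aq. work-up
Reagents that add atoms: none
Why: CBS (oxazaborolidine) reduction used as a desymmetrisation of a prochiral 2,2-disubstituted 1,3-dione, in which the (R)-catalyst should give the (S)-carbinol (quaternary carbon as the large group) and hydride should enter anti to the bulkier CH2OTBS arm, so that OH ends cis to CH2OTBS and the quaternary carbon (future C-4) becomes S.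

Step 4
Reactants: 4 (2S,3S)-2-[(tert-butyldimethylsilyloxy)methyl]-3-hydroxy-2-methylcyclohexan-1-one
Product: 5 (2S,3S)-3-(tert-butyldimethylsilyloxy)-2-[(tert-butyldimethylsilyloxy)methyl]-2-methylcyclohexan-1-one
Conditions: TBSOTf, 2,6-lutidine, CH2Cl2, 0 °C
Reagents that add atoms: tert-butyldimethylsilyl trifluoromethanesulfonate CC(C)(C)[Si](C)(C)OS(=O)(=O)C(F)(F)F
Why: Standard silylation of the hindered secondary alcohol gives the future 3β-OTBS group, which protects the carbinol through the base steps and later shields the β face in the cycloaddition.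

Step 5
Reactants: 5 (2S,3S)-3-(tert-butyldimethylsilyloxy)-2-[(tert-butyldimethylsilyloxy)methyl]-2-methylcyclohexan-1-one
Product: 6 (2S,3S,6RS)-3-(tert-butyldimethylsilyloxy)-2-[(tert-butyldimethylsilyloxy)methyl]-2,6-dimethylcyclohexan-1-one (C-6 epimer mixture)
Conditions: LDA, THF, −78 °C; MeI, −78 → −20 °C
Reagents that add atoms: iodomethane CI
Why: Enolate alkylation at the only enolisable α-carbon (the other is quaternary) introduces the future C-20 methyl on the future C-10, and the new stereocentre is irrelevant because both epimers converge on the same enolate in step 6.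

Step 6
Reactants: 6 (2S,3S,6RS)-3-(tert-butyldimethylsilyloxy)-2-[(tert-butyldimethylsilyloxy)methyl]-2,6-dimethylcyclohexan-1-one
Product: 7 (5S,6S)-5-(tert-butyldimethylsilyloxy)-6-[(tert-butyldimethylsilyloxy)methyl]-2,6-dimethylcyclohex-1-en-1-yl trifluoromethanesulfonate
Conditions: KHMDS, THF, −78 → 0 °C; PhNTf2, 0 °C → rt
Reagents that add atoms: N-phenylbis(trifluoromethanesulfonimide) O=S(=O)(N(c1ccccc1)S(=O)(=O)C(F)(F)F)C(F)(F)F
Why: Enol triflate formation is regiospecific because deprotonation can only occur at the methine carbon, giving the tetrasubstituted enol triflate (the future C5=C10 bond).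

Step 7
Reactants: 7 (5S,6S)-5-(tert-butyldimethylsilyloxy)-6-[(tert-butyldimethylsilyloxy)methyl]-2,6-dimethylcyclohex-1-en-1-yl trifluoromethanesulfonate; 8 tributyl(1-ethoxyvinyl)stannane
Product: 9 (3S,4S)-4-(tert-butyldimethylsilyloxy)-3-[(tert-butyldimethylsilyloxy)methyl]-2-(1-ethoxyethenyl)-1,3-dimethylcyclohex-1-ene
Conditions: Pd(PPh3)4 (5 mol%), LiCl (3 equiv), THF, reflux
Reagents that add atoms: none
Why: Stille coupling of an enol triflate with an α-alkoxyvinylstannane (LiCl assists transmetalation) gives the 2-ethoxy-1,3-diene directly, bringing C-6, C-7 and the C-6 oxygen without touching a stereocentre.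

Step 8
Reactants: 9 (3S,4S)-4-(tert-butyldimethylsilyloxy)-3-[(tert-butyldimethylsilyloxy)methyl]-2-(1-ethoxyethenyl)-1,3-dimethylcyclohex-1-ene; 10 methyl but-2-ynoate
Product: 11 methyl 3β,19-bis(tert-butyldimethylsilyloxy)-6-ethoxy-12,13,14,15,16-pentanorlabda-5,8-dien-11-oate
Conditions: 10 (5 equiv), BHT (cat.), PhMe, 150 °C, sealed tube
Reagents that add atoms: none
Why: Thermal, concerted but asynchronous normal-electron-demand [4+2] cycloaddition in which the 2-ethoxy diene C7=C6(OEt)–C5=C10 (largest HOMO coefficient at C-7) bonds first to the β-carbon C-8 of the alkynoate and then through C-9 to the fully substituted terminus C-10; the closest known reaction type is the Diels–Alder reaction of 1-vinyl-2-methylcyclohexene-type and 2-alkoxy or 2-silyloxy dienes with acetylenic esters, which builds decalins with an angular quaternary carbon. Ring B is closed by intermolecular [4+2] annulation across C-7 and C-10, forming C7–C8 and C9–C10 in one operation and delivering the tetrasubstituted C8=C9 alkene, C-11 at the ester level and C-6 at the ketone level as the C5=C6 enol ether. The only new stereocentre, quaternary C-10, is controlled by ring A: the 3β-OTBS and 4β-CH2OTBS groups both lie on the β face and one of them is pseudoaxial in either half-chair, so the alkyne should add to the α face and place CH3-20 cis to C-19. Regioselectivity (C-9 to C-10, ethoxy and ester "para") is required and is secured because the 2-donor and the 1,1-dialkyl terminus both direct the ester-bearing carbon to C-10, while a linear alkyne raises no endo/exo question. π-Facial selectivity is the second requirement and rests on the two β-silyloxy groups, which is why C-3 is carried as the 3β epimer and inverted later.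

Step 9
Reactants: 11 methyl 3β,19-bis(tert-butyldimethylsilyloxy)-6-ethoxy-12,13,14,15,16-pentanorlabda-5,8-dien-11-oate
Product: 12 3β,19-bis(tert-butyldimethylsilyloxy)-6-ethoxy-12,13,14,15,16-pentanorlabda-5,8-dien-11-ol
Conditions: DIBAL-H (3 equiv), CH2Cl2, −78 → −20 °C; Rochelle salt
Reagents that add atoms: none
Why: 1,2-Reduction of the hindered conjugated ester gives the primary allylic alcohol, and the silyl ethers and the enol ether are inert to DIBAL-H.

Step 10
Reactants: 12 3β,19-bis(tert-butyldimethylsilyloxy)-6-ethoxy-12,13,14,15,16-pentanorlabda-5,8-dien-11-ol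
Product: 14 11-bromo-3β,19-bis(tert-butyldimethylsilyloxy)-6-ethoxy-12,13,14,15,16-pentanorlabda-5,8-diene, via allylic mesylate 13 (not isolated)
Conditions: MsCl, Et3N, CH2Cl2, −40 °C; then LiBr, THF, −40 → 0 °C
Reagents that add atoms: methanesulfonyl chloride CS(=O)(=O)Cl (in 13 only); lithium bromide [Li+].[Br-]
Why: Mesylation and in situ SN2 displacement by bromide under non-acidic conditions (so the enol ether survives) should give the primary allylic bromide, the preferred regioisomer of this allylic system.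

Step 11
Reactants: 14 11-bromo-3β,19-bis(tert-butyldimethylsilyloxy)-6-ethoxy-12,13,14,15,16-pentanorlabda-5,8-diene; 15 allyl acetoacetate (prop-2-enyl 3-oxobutanoate)
Product: 16 allyl 3β,19-bis(tert-butyldimethylsilyloxy)-6-ethoxy-13-oxo-16-norlabda-5,8-dien-15-oate
Conditions: 15, NaH, THF, 0 °C; n-BuLi, 0 °C; then 14, 0 °C → rt
Reagents that add atoms: none
Why: γ-Alkylation of the acetoacetate dianion (the more basic terminal carbanion reacts) with the primary allylic bromide forms C11–C12 and brings C-12 to C-15.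

Step 12
Reactants: 16 allyl 3β,19-bis(tert-butyldimethylsilyloxy)-6-ethoxy-13-oxo-16-norlabda-5,8-dien-15-oate
Product: 17 allyl (13Z)-3β,19-bis(tert-butyldimethylsilyloxy)-13-(diethoxyphosphoryloxy)-6-ethoxy-16-norlabda-5,8,13-trien-15-oate
Conditions: NaH, Et2O, 0 °C; ClP(O)(OEt)2, 0 °C
Reagents that add atoms: diethyl chlorophosphate CCOP(=O)(Cl)OCC
Why: O-Phosphorylation of the chelated sodium Z-enolate of the β-keto ester in ether should give the (Z)-enol phosphate, which fixes the geometry of the later trisubstituted alkene.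

Step 13
Reactants: 17 allyl (13Z)-3β,19-bis(tert-butyldimethylsilyloxy)-13-(diethoxyphosphoryloxy)-6-ethoxy-16-norlabda-5,8,13-trien-15-oate
Product: 18 allyl (13E)-3β,19-bis(tert-butyldimethylsilyloxy)-6-ethoxylabda-5,8,13-trien-15-oate
Conditions: Me2CuLi (from MeLi and CuI), Et2O, −78 → −45 °C
Reagents that add atoms: lithium dimethylcuprate [Li+].C[Cu-]C
Why: Cuprate substitution of the enol phosphate (addition–elimination with retention) turns the Z-enol phosphate into the (13E)-3-methyl enoate, and at or below −45 °C the allyl ester should be spared.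

Step 14
Reactants: 18 allyl (13E)-3β,19-bis(tert-butyldimethylsilyloxy)-6-ethoxylabda-5,8,13-trien-15-oate
Product: 19 allyl (13E)-6-ethoxy-3β,19-dihydroxylabda-5,8,13-trien-15-oate
Conditions: TBAF (4 equiv), THF, rt → 40 °C
Reagents that add atoms: none
Why: Fluoride cleaves both silyl ethers while the acid-labile enol ether (the masked 6-ketone) and the allyl ester remain.

Step 15
Reactants: 19 allyl (13E)-6-ethoxy-3β,19-dihydroxylabda-5,8,13-trien-15-oate
Product: 20 allyl (13E)-6-ethoxy-3β-hydroxy-19-(3-methylbutanoyloxy)labda-5,8,13-trien-15-oate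
Conditions: 3-methylbutanoyl chloride (1.1 equiv), pyridine, CH2Cl2, −30 °C
Reagents that add atoms: 3-methylbutanoyl chloride CC(C)CC(=O)Cl
Why: Acylation of the primary C-19 hydroxyl should be faster than that of the secondary C-3 hydroxyl flanked by quaternary C-4, giving the 19-monoester.

Step 16
Reactants: 20 allyl (13E)-6-ethoxy-3β-hydroxy-19-(3-methylbutanoyloxy)labda-5,8,13-trien-15-oate
Product: 22 allyl (13E)-19-(3-methylbutanoyloxy)-3,6-dioxo-5α-labda-8,13-dien-15-oate, via 3-keto enol ether 21 (not isolated)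
Conditions: DMP, pyridine, CH2Cl2, 0 °C; then 10% aq. (CO2H)2, THF, rt
Reagents that add atoms: water O
Why: Dess–Martin oxidation removes the temporary 3β stereocentre, then mild acid hydrolysis of the enol ether unmasks the 6-ketone, with C-5 protonated from the open α face and any cis-fused isomer equilibrating through the enol to the trans-fused 5α-H ketone, while the weak acid should avoid conjugation of the β,γ-enone.

Step 17
Reactants: 22 allyl (13E)-19-(3-methylbutanoyloxy)-3,6-dioxo-5α-labda-8,13-dien-15-oate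
Product: 23 allyl (13E)-3α,6β-dihydroxy-19-(3-methylbutanoyloxy)labda-8,13-dien-15-oate
Conditions: L-Selectride (3 equiv), THF, −78 → −40 °C; H2O
Reagents that add atoms: none
Why: The bulky trialkylborohydride should attack both ketones from the equatorial direction, giving the axial 3α-alcohol at C-3 and, by α-face attack at C-6 (the β face is blocked by the syn-axial C-19 and C-20 groups), the axial 6β-alcohol, while the esters and the β,β-disubstituted enoate are not reduced at this temperature.

Step 18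
Reactants: 23 allyl (13E)-3α,6β-dihydroxy-19-(3-methylbutanoyloxy)labda-8,13-dien-15-oate
Product: 24 allyl (13E)-6β-hydroxy-3α,19-bis(3-methylbutanoyloxy)labda-8,13-dien-15-oate
Conditions: (Me2CHCH2CO)2O, Et3N, DMAP (cat.), CH2Cl2, 0 °C → rt
Reagents that add atoms: 3-methylbutanoic anhydride CC(C)CC(=O)OC(=O)CC(C)C
Why: DMAP-catalysed acylation should esterify the axial 3α-hydroxyl, whereas the 6β-hydroxyl, 1,3-diaxial to both C-19 and C-20, is too hindered to react under these conditions.

Step 19
Reactants: 24 allyl (13E)-6β-hydroxy-3α,19-bis(3-methylbutanoyloxy)labda-8,13-dien-15-oate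
Product: 25 (13E)-6β-hydroxy-3α,19-bis(3-methylbutanoyloxy)labda-8,13-dien-15-oic acid (CNP0333611.1)
Conditions: Pd(PPh3)4 (5 mol%), morpholine, THF, rt; citric acid work-up
Reagents that add atoms: none
Why: Pd(0)-catalysed allyl transfer to morpholine (Tsuji–Trost-type deallylation) frees the acid under neutral conditions that leave the two 3-methylbutanoates, the free 6β-alcohol and both alkenes untouched.

**Compound list**
1 | 2-methylcyclohexane-1,3-dione | CC1C(=O)CCCC1=O | starting material
2 | 2-(hydroxymethyl)-2-methylcyclohexane-1,3-dione | CC1(CO)C(=O)CCCC1=O | intermediate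
3 | 2-[(tert-butyldimethylsilyloxy)methyl]-2-methylcyclohexane-1,3-dione | CC1(CO[Si](C)(C)C(C)(C)C)C(=O)CCCC1=O | intermediate
4 | (2S,3S)-2-[(tert-butyldimethylsilyloxy)methyl]-3-hydroxy-2-methylcyclohexan-1-one | O=C1CCC[C@H](O)[C@]1(C)CO[Si](C)(C)C(C)(C)C | intermediate
5 | (2S,3S)-3-(tert-butyldimethylsilyloxy)-2-[(tert-butyldimethylsilyloxy)methyl]-2-methylcyclohexan-1-one | O=C1CCC[C@H](O[Si](C)(C)C(C)(C)C)[C@]1(C)CO[Si](C)(C)C(C)(C)C | intermediate
6 | (2S,3S,6RS)-3-(tert-butyldimethylsilyloxy)-2-[(tert-butyldimethylsilyloxy)methyl]-2,6-dimethylcyclohexan-1-one (C-6 epimer mixture) | O=C1C(C)CC[C@H](O[Si](C)(C)C(C)(C)C)[C@]1(C)CO[Si](C)(C)C(C)(C)C | intermediate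
7 | (5S,6S)-5-(tert-butyldimethylsilyloxy)-6-[(tert-butyldimethylsilyloxy)methyl]-2,6-dimethylcyclohex-1-en-1-yl trifluoromethanesulfonate | CC1=C(OS(=O)(=O)C(F)(F)F)[C@@](C)(CO[Si](C)(C)C(C)(C)C)[C@@H](O[Si](C)(C)C(C)(C)C)CC1 | intermediate
8 | tributyl(1-ethoxyvinyl)stannane | CCCC[Sn](CCCC)(CCCC)C(=C)OCC | starting material
9 | (3S,4S)-4-(tert-butyldimethylsilyloxy)-3-[(tert-butyldimethylsilyloxy)methyl]-2-(1-ethoxyethenyl)-1,3-dimethylcyclohex-1-ene | CC1=C(C(=C)OCC)[C@@](C)(CO[Si](C)(C)C(C)(C)C)[C@@H](O[Si](C)(C)C(C)(C)C)CC1 | intermediate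
10 | methyl but-2-ynoate | CC#CC(=O)OC | starting material
11 | methyl 3β,19-bis(tert-butyldimethylsilyloxy)-6-ethoxy-12,13,14,15,16-pentanorlabda-5,8-dien-11-oate | CC1=C(C(=O)OC)[C@@]2(C)CC[C@H](O[Si](C)(C)C(C)(C)C)[C@](C)(CO[Si](C)(C)C(C)(C)C)C2=C(OCC)C1 | intermediate
12 | 3β,19-bis(tert-butyldimethylsilyloxy)-6-ethoxy-12,13,14,15,16-pentanorlabda-5,8-dien-11-ol | CC1=C(CO)[C@@]2(C)CC[C@H](O[Si](C)(C)C(C)(C)C)[C@](C)(CO[Si](C)(C)C(C)(C)C)C2=C(OCC)C1 | intermediate
13 | 3β,19-bis(tert-butyldimethylsilyloxy)-6-ethoxy-12,13,14,15,16-pentanorlabda-5,8-dien-11-yl methanesulfonate | CC1=C(COS(C)(=O)=O)[C@@]2(C)CC[C@H](O[Si](C)(C)C(C)(C)C)[C@](C)(CO[Si](C)(C)C(C)(C)C)C2=C(OCC)C1 | intermediate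
14 | 11-bromo-3β,19-bis(tert-butyldimethylsilyloxy)-6-ethoxy-12,13,14,15,16-pentanorlabda-5,8-diene | CC1=C(CBr)[C@@]2(C)CC[C@H](O[Si](C)(C)C(C)(C)C)[C@](C)(CO[Si](C)(C)C(C)(C)C)C2=C(OCC)C1 | intermediate
15 | allyl acetoacetate (prop-2-enyl 3-oxobutanoate) | CC(=O)CC(=O)OCC=C | starting material
16 | allyl 3β,19-bis(tert-butyldimethylsilyloxy)-6-ethoxy-13-oxo-16-norlabda-5,8-dien-15-oate | CC1=C(CCC(=O)CC(=O)OCC=C)[C@@]2(C)CC[C@H](O[Si](C)(C)C(C)(C)C)[C@](C)(CO[Si](C)(C)C(C)(C)C)C2=C(OCC)C1 | intermediate
17 | allyl (13Z)-3β,19-bis(tert-butyldimethylsilyloxy)-13-(diethoxyphosphoryloxy)-6-ethoxy-16-norlabda-5,8,13-trien-15-oate | CC1=C(CC/C(OP(=O)(OCC)OCC)=C/C(=O)OCC=C)[C@@]2(C)CC[C@H](O[Si](C)(C)C(C)(C)C)[C@](C)(CO[Si](C)(C)C(C)(C)C)C2=C(OCC)C1 | intermediate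
18 | allyl (13E)-3β,19-bis(tert-butyldimethylsilyloxy)-6-ethoxylabda-5,8,13-trien-15-oate | CC1=C(CC/C(C)=C/C(=O)OCC=C)[C@@]2(C)CC[C@H](O[Si](C)(C)C(C)(C)C)[C@](C)(CO[Si](C)(C)C(C)(C)C)C2=C(OCC)C1 | intermediate
19 | allyl (13E)-6-ethoxy-3β,19-dihydroxylabda-5,8,13-trien-15-oate | CC1=C(CC/C(C)=C/C(=O)OCC=C)[C@@]2(C)CC[C@H](O)[C@](C)(CO)C2=C(OCC)C1 | intermediate
20 | allyl (13E)-6-ethoxy-3β-hydroxy-19-(3-methylbutanoyloxy)labda-5,8,13-trien-15-oate | CC1=C(CC/C(C)=C/C(=O)OCC=C)[C@@]2(C)CC[C@H](O)[C@](C)(COC(=O)CC(C)C)C2=C(OCC)C1 | intermediate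
21 | allyl (13E)-6-ethoxy-19-(3-methylbutanoyloxy)-3-oxolabda-5,8,13-trien-15-oate | CC1=C(CC/C(C)=C/C(=O)OCC=C)[C@@]2(C)CCC(=O)[C@](C)(COC(=O)CC(C)C)C2=C(OCC)C1 | intermediate
22 | allyl (13E)-19-(3-methylbutanoyloxy)-3,6-dioxo-5α-labda-8,13-dien-15-oate | CC1=C(CC/C(C)=C/C(=O)OCC=C)[C@@]2(C)CCC(=O)[C@](C)(COC(=O)CC(C)C)[C@@H]2C(=O)C1 | intermediate
23 | allyl (13E)-3α,6β-dihydroxy-19-(3-methylbutanoyloxy)labda-8,13-dien-15-oate | CC1=C(CC/C(C)=C/C(=O)OCC=C)[C@@]2(C)CC[C@@H](O)[C@](C)(COC(=O)CC(C)C)[C@@H]2[C@H](O)C1 | intermediate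
24 | allyl (13E)-6β-hydroxy-3α,19-bis(3-methylbutanoyloxy)labda-8,13-dien-15-oate | CC1=C(CC/C(C)=C/C(=O)OCC=C)[C@@]2(C)CC[C@@H](OC(=O)CC(C)C)[C@](C)(COC(=O)CC(C)C)[C@@H]2[C@H](O)C1 | intermediate
25 | (13E)-6β-hydroxy-3α,19-bis(3-methylbutanoyloxy)labda-8,13-dien-15-oic acid (CNP0333611.1) | CC1=C(CC/C(C)=C/C(=O)O)[C@@]2(C)CC[C@@H](OC(=O)CC(C)C)[C@](C)(COC(=O)CC(C)C)[C@@H]2[C@H](O)C1 | target

Total step count: 19
Longest linear sequence: 19 steps (from 1 to 25)

**Steps most likely to fail**

Step 8 (Diels–Alder). The cycloaddition at the fully substituted, inside-methyl diene terminus may be too slow at temperatures the enol ether tolerates, or may lose α-face selectivity at the temperature it needs. Fallback: setting out from diene 9, cycloaddition with ethyl buta-2,3-dienoate (PhMe, 90–110 °C) is used instead. This allenic ester reacts through its α,β double bond with the same regiochemistry and is a much better dienophile than a β-methyl alkynoate. It would give ethyl 3β,19-bis(tert-butyldimethylsilyloxy)-6-ethoxy-12,13,14,15,16-pentanorlabda-5,8(17)-dien-11-oate F1 as a C-9 epimer mixture. DBU (CH2Cl2, rt) would then move the exocyclic C8=C17 bond into conjugation to give ethyl 3β,19-bis(tert-butyldimethylsilyloxy)-6-ethoxy-12,13,14,15,16-pentanorlabda-5,8-dien-11-oate F2. DIBAL-H reduction of F2 comes back to the route at alcohol 12.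

Step 3 (desymmetrising reduction). The catalyst may differentiate poorly between the two enantiotopic carbonyl groups, or between the faces flanked by CH3 and CH2OTBS, and over-reduction to the diol may compete. Fallback: setting out from dione 3 and coming back at ketol 4, the oxazaborolidine reduction is replaced by an enzymatic desymmetrisation (baker's yeast whole cells, or an isolated ketoreductase with NADPH/glucose dehydrogenase recycling). This is the classical biocatalytic route to (2S,3S)-3-hydroxy-2,2-disubstituted cyclohexanones, with the hydroxyl cis to the larger 2-substituent. This fallback makes no new compound (F0).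

Step 17 (double reduction). The basic hydride may enolise the β,γ-unsaturated 6-ketone toward C-7 and so move the C8=C9 bond into conjugation; reduction at the hindered C-6 carbonyl may be sluggish; or equatorial delivery at C-3 may be incomplete. Fallback: setting out from 3-keto enol ether 21 (isolated after the oxidation stage of step 16, before hydrolysis), C-3 is dealt with while C-6 is still masked. L-Selectride (THF, −78 °C) would give allyl (13E)-6-ethoxy-3α-hydroxy-19-(3-methylbutanoyloxy)labda-5,8,13-trien-15-oate F3. Acylation with 3-methylbutanoic anhydride/DMAP would give allyl (13E)-6-ethoxy-3α,19-bis(3-methylbutanoyloxy)labda-5,8,13-trien-15-oate F4. Oxalic acid hydrolysis would give allyl (13E)-3α,19-bis(3-methylbutanoyloxy)-6-oxo-5α-labda-8,13-dien-15-oate F5. Immediate non-basic Luche reduction (NaBH4, CeCl3, MeOH, −78 °C; hydride from the α face) comes back to the route at ester 24, which also removes the need to differentiate the 3α- and 6β-hydroxyls in step 18.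

Further compounds
F0 | step 3 | none | none
F1 | step 8 | ethyl 3β,19-bis(tert-butyldimethylsilyloxy)-6-ethoxy-12,13,14,15,16-pentanorlabda-5,8(17)-dien-11-oate (C-9 epimer mixture) | C=C1C(C(=O)OCC)[C@@]2(C)CC[C@H](O[Si](C)(C)C(C)(C)C)[C@](C)(CO[Si](C)(C)C(C)(C)C)C2=C(OCC)C1
F2 | step 8 | ethyl 3β,19-bis(tert-butyldimethylsilyloxy)-6-ethoxy-12,13,14,15,16-pentanorlabda-5,8-dien-11-oate | CC1=C(C(=O)OCC)[C@@]2(C)CC[C@H](O[Si](C)(C)C(C)(C)C)[C@](C)(CO[Si](C)(C)C(C)(C)C)C2=C(OCC)C1
F3 | step 17 | allyl (13E)-6-ethoxy-3α-hydroxy-19-(3-methylbutanoyloxy)labda-5,8,13-trien-15-oate | CC1=C(CC/C(C)=C/C(=O)OCC=C)[C@@]2(C)CC[C@@H](O)[C@](C)(COC(=O)CC(C)C)C2=C(OCC)C1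
F4 | step 17 | allyl (13E)-6-ethoxy-3α,19-bis(3-methylbutanoyloxy)labda-5,8,13-trien-15-oate | CC1=C(CC/C(C)=C/C(=O)OCC=C)[C@@]2(C)CC[C@@H](OC(=O)CC(C)C)[C@](C)(COC(=O)CC(C)C)C2=C(OCC)C1
F5 | step 17 | allyl (13E)-3α,19-bis(3-methylbutanoyloxy)-6-oxo-5α-labda-8,13-dien-15-oate | CC1=C(CC/C(C)=C/C(=O)OCC=C)[C@@]2(C)CC[C@@H](OC(=O)CC(C)C)[C@](C)(COC(=O)CC(C)C)[C@@H]2C(=O)C1
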